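The plan cuts the two bonds that converge on the diosphenol of the tetracyclic half. One runs from the gem-dimethyl carbon to the ring-fusion CH (six-membered ring A). The other runs from the angular-methyl carbon to the enol CH carbon (cyclopentane ring B). That enol carbon is a π-nucleophile three atoms from an E-trisubstituted alkene, so one proton-triggered cation–olefin cascade on bridged diosphenol 21 should close both rings and set both stereocentres. Precursor 21 is a bicyclo[3.2.1]octenedione made by (5+2) cycloaddition. It carries an (E)-iodoalkenyl handle and a bridgehead (R)-carbinol bearing the E-dienyl chain and an 8-phenylmenthyl ester. The labdane half, from abietic acid, is attached last at the vinyl iodide.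

Key step: step 11

Remarks on the chemistry (assumptions)
- **Core numbering:** C1 isopropyl bridgehead, C2 ketone, C3 enol C–OH, C4 enol CH, C5 bridgehead bearing the carbinol, C6 CH2, C7 CH bearing the alkenyl group, C8 one-carbon ketone bridge.
- **Structure check of 39:** The A/B fusion is trans (angular methyl anti to the ring-fusion H). The formyl group is cis to the gem-dimethyl carbon and to the C8 bridge. The C7 alkenyl group is endo, that is, syn to the enone bridge. Labdane C4, C5, C9 and C10 have the configuration of abietic acid. An E inner alkene with anti addition gives exactly this fusion.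
- **Ester choice:** The ester stays on the carbinol through the cascade because it holds back ionisation. It is an 8-phenylmenthyl ester because the auxiliary sets the carbinol, screens one quinone face in the cycloaddition, tolerates SnCl4 and leaves in the reduction.
- **Ester to aldehyde:** No hydride can be expected to reduce a hindered ester selectively beside the C2 and C8 ketones. All three carbonyl groups are therefore reduced together (step 13), and the three alcohols are oxidised together after the fragment union (step 23).
- **Provisional centres:** The C2 and C8 carbinol centres of 24 and 37 are drawn as expected from the less hindered approach. C12 of 33 is an epimer mixture and is drawn without configuration. All three centres are erased later.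
- **Labdane acid:** It is masked as its 2-(trimethylsilyl)ethyl ester, because the β-diketone of the target would not survive saponification of a hindered ester.
- **Arene choice:** 1,2,4-Trimethoxybenzene already holds the three ring oxygens and shortens the arene part.

Step 1
Reactants: 1 1,2,4-trimethoxybenzene
Product: 3 2-(2,3,6-trimethoxyphenyl)propan-2-ol, via 2,3,6-trimethoxyphenyllithium 2 (not isolated)
Conditions: n-BuLi, THF, 0 °C to rt; acetone, −78 °C to rt; H2O
Reagents that add atoms: acetone, CC(C)=O
Why: Directed ortho-metalation takes the proton flanked by two methoxy groups, and 1,2-addition of the aryllithium to acetone puts the three-carbon unit between the two oxygens.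

Step 2
Reactants: 3 2-(2,3,6-trimethoxyphenyl)propan-2-ol
Product: 4 2-isopropyl-1,3,4-trimethoxybenzene
Conditions: Et3SiH, CF3CO2H, CH2Cl2, 0 °C to rt
Reagents that add atoms: none
Why: Ionic hydrogenation, in which the electron-rich tertiary benzylic cation formed in acid is trapped by silane hydride and no other reducible group is present.

Step 3
Reactants: 5 (1R,2S,5R)-8-phenylmenthol; 4 2-isopropyl-1,3,4-trimethoxybenzene
Product: 7 (1R,2S,5R)-8-phenylmenthyl (3-isopropyl-2,4,5-trimethoxyphenyl)glyoxylate, via 8-phenylmenthyl chlorooxoacetate 6 (not isolated)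
Conditions: 5, (COCl)2 (excess), CH2Cl2, 0 °C to rt, evaporate; 4, TiCl4, CH2Cl2, −20 to 0 °C
Reagents that add atoms: oxalyl chloride, O=C(Cl)C(=O)Cl
Why: O-Acylation of the auxiliary alcohol by excess oxalyl chloride followed by Friedel–Crafts acylation, which should go to the ring position para to the central methoxy group and ortho to the outer one, the more activated of the two free sites and the one that halogenation of this arene also uses.

Step 4
Reactants: 8 6-methylhept-5-en-2-one
Product: 10 6-methylhept-5-en-1-yne, via diethyl 6-methylhepta-1,5-dien-2-yl phosphate 9 (not isolated)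
Conditions: LiN(iPr)2, THF, −78 °C; ClP(O)(OEt)2, to rt; LiN(iPr)2 (2.2 equiv), −78 °C to rt; H2O
Reagents that add atoms: none
Why: Methyl ketone to terminal alkyne conversion through kinetic enolate O-phosphorylation on the methyl side and base-induced elimination of diethyl phosphate.

Step 5
Reactants: 10 6-methylhept-5-en-1-yne
Product: 12 (E)-1-iodo-2,6-dimethylhepta-1,5-diene, via (E)-(2,6-dimethylhepta-1,5-dienyl)dimethylalane 11 (not isolated)
Conditions: Me3Al, Cp2ZrCl2 (cat.), CH2Cl2, 0 °C to rt; I2, THF, −30 to 0 °C
Reagents that add atoms: trimethylaluminium, C[Al](C)C; iodine, II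
Why: Negishi carboalumination adds methyl and aluminium syn across the alkyne with aluminium at the terminus, and iodinolysis with retention fixes the E geometry.

Step 6
Reactants: 12 (E)-1-iodo-2,6-dimethylhepta-1,5-diene; 7 (1R,2S,5R)-8-phenylmenthyl (3-isopropyl-2,4,5-trimethoxyphenyl)glyoxylate
Product: 15 8-phenylmenthyl (2R,3E)-2-hydroxy-2-(3-isopropyl-2,4,5-trimethoxyphenyl)-4,8-dimethylnona-3,7-dienoate, via dienyllithium 13 (not isolated), via dienylmagnesium bromide 14 (not isolated)
Conditions: 12, t-BuLi (2 equiv), Et2O, −78 °C; MgBr2·OEt2, −78 to 0 °C; 7, THF, −78 °C; H2O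
Reagents that add atoms: none
Why: Auxiliary-controlled Grignard addition to an α-keto ester, in which exchange and transmetalation keep the E geometry, the ketone is far more electrophilic than the hindered ester, and the phenyl ring of the 8-phenylmenthyl group covers one face of the magnesium-chelated dicarbonyl so that attack on the open Si face sets the (R)-carbinol, any minor diastereomer being removed by chromatography.

Step 7
Reactants: 15 8-phenylmenthyl (2R,3E)-2-hydroxy-2-(3-isopropyl-2,4,5-trimethoxyphenyl)-4,8-dimethylnona-3,7-dienoate
Product: 16 methoxyquinone: 3-isopropyl-2-methoxy-1,4-benzoquinone carrying at C5 the (R)-carbinol side chain of 15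
Conditions: (NH4)2Ce(NO3)6, MeCN–H2O, 0 °C
Reagents that add atoms: water, O
Why: Oxidative demethylation of a hydroquinone dimethyl ether, in which the para pair of methoxy groups is lost to give the p-quinone, the third methoxy group stays as a vinylogous ester, and isolated trisubstituted alkenes, the tertiary alcohol and the ester pass these conditions.

Step 8
Reactants: 16 methoxyquinone
Product: 17 hydroxyquinone: 2-hydroxy-3-isopropyl-1,4-benzoquinone carrying at C5 the (R)-carbinol side chain of 15
Conditions: NaOH (aq), THF, 0 °C; HCl (aq) to pH 3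
Reagents that add atoms: sodium hydroxide, [Na+].[OH-]
Why: Addition–elimination at a vinylogous ester, in which hydroxide displaces methoxide from the quinone far faster than it can attack the hindered secondary-alkyl ester, and acidification returns the free hydroxyquinone whose proton loss will make the cycloaddition irreversible.

Step 9
Reactants: 18 but-1-en-3-yne
Product: 20 (E)-1-iodo-2-methylbuta-1,3-diene, via (E)-(2-methylbuta-1,3-dienyl)dimethylalane 19 (not isolated)
Conditions: Me3Al, Cp2ZrCl2 (cat.), CH2Cl2, 0 °C to rt; I2, THF, −30 °C
Reagents that add atoms: trimethylaluminium, C[Al](C)C; iodine, II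
Why: Negishi carboalumination of the enyne occurs only at the alkyne, syn and with aluminium at the terminus, and iodinolysis with retention gives the E iododiene.

Step 10
Reactants: 17 hydroxyquinone; 20 (E)-1-iodo-2-methylbuta-1,3-diene
Product: 21 bridged diosphenol (key-step precursor): (1R,5R,7R)-3-hydroxy-1-isopropyl-7-endo-[(E)-1-iodoprop-1-en-2-yl]bicyclo[3.2.1]oct-3-ene-2,8-dione whose C5 carries the (R)-carbinol C(OH)(CO2-8-phenylmenthyl)[(E)-2,6-dimethylhepta-1,5-dienyl]
Conditions: 20 (5 equiv), BF3·OEt2, 4 Å MS, CH2Cl2, −78 to −40 °C
Reagents that add atoms: none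
Why: Perezone-type Lewis acid (5+2) cycloaddition, in which boron chelation of the hydroxy-carbonyl pair gives the oxidopentadienyl cation, the CH2 end of the diene bonds to the side-chain-bearing carbon β to the chelated carbonyl and the allyl-cation end to the isopropyl-bearing enol carbon in an endo alignment, while the rotamer with the carbinol OH hydrogen-bonded to the neighbouring quinone carbonyl places the bulky ester and its stacking phenyl ring under one face so that the diene should arrive on the other, a minor face isomer being removed by chromatography.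

Step 11
Reactants: 21 bridged diosphenol (key-step precursor)
Product: 22 tetracyclic hydroxy ester vinyl iodide (key-step product): 21 after closure of trans-fused rings A and B, with new bonds gem-dimethyl carbon to ring-fusion CH and angular-methyl carbon to C4, and the diosphenol restored
Conditions: SnCl4, (R)-2'-methoxy-1,1'-binaphthalen-2-ol, toluene–CH2Cl2, −78 °C
Reagents that add atoms: none
Why: Proposed new method: The proton of the SnCl4-bound binaphthol adds in the Markovnikov sense to the terminal trisubstituted alkene, the tertiary cation at the gem-dimethyl carbon is taken by the CH end of the inner E-alkene, the new tertiary cation at the methyl-bearing carbon is taken by the enol carbon C4, and loss of the C4 proton restores the diosphenol, so the step is an isomerisation. The closest known reactions are polyene cyclisations induced by Lewis-acid-assisted Brønsted acids and ended by arenes or enol derivatives, cationic closures of the 6-5-6 hydrofluorene skeleton, and the α-tert-alkylation of enol derivatives by tertiary cations; a five-ring termination on a bridged diosphenol has not been shown. Ring A closes 6-endo-trig through a chair, and ring B closes 5-exo with the enol double bond outside the new ring (enolexo). The ring-fusion CH and the angular-methyl carbon are set trans to each other by antiperiplanar addition across the E-alkene, and their absolute sense is set by the core: the C5–carbinol bond lies almost in the enol plane and tilts toward the C8 bridge, so the three-atom tether can lay the alkene only over that enol face and the first cation must add from outside, while the (R)-acid, the antipode that induces this A-ring sense in simple polyprenoids, is expected to be matched. The step needs protonation at one of four C=C bonds, which the substrate secures because the inner alkene is deactivated and shielded by the oxygenated quaternary carbinol, the iodoalkene by iodine and the enone by its carbonyl. The carbinol should not ionise because its cation would sit next to the ester carbonyl, and 8-phenylmenthyl esters stand SnCl4 at −78 °C.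

Step 12
Reactants: 22 tetracyclic hydroxy ester vinyl iodide
Product: 23 C3-O-TBS ether of 22
Conditions: TBSOTf, 2,6-lutidine, CH2Cl2, −78 to 0 °C
Reagents that add atoms: tert-butyldimethylsilyl triflate, CC(C)(C)[Si](C)(C)OS(=O)(=O)C(F)(F)F
Why: O-Silylation of the acidic enol, in which the tertiary carbinol buried between fully substituted carbons should not react at low temperature and the silyl enol ether masks the diosphenol for the reduction, the coupling and the oxidation.

Step 13
Reactants: 23 C3-O-TBS ether of 22
Product: 24 tetraol vinyl iodide: 23 with CH2OH in place of the ester and secondary alcohols at C2 and C8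
Conditions: i-Bu2AlH (excess), CH2Cl2, −78 to 0 °C; aq. KNaC4H4O6
Reagents that add atoms: none
Why: Exhaustive hydride reduction of the ester (activated by the aluminium alkoxide of the neighbouring tertiary OH) and of both ketones, with silyl enol ether and vinyl iodide inert; hydride should reach C8 from over the enol ether bridge and C2 from the side of the C8 bridge, but both new centres are erased in step 23.

Step 14
Reactants: 25 abietic acid
Product: 26 2-(trimethylsilyl)ethyl abietate
Conditions: Me3SiCH2CH2OH, PPh3, DIAD, THF, 0 °C to rt
Reagents that add atoms: 2-(trimethylsilyl)ethanol, C[Si](C)(C)CCO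
Why: Mitsunobu esterification, in which the hindered C18 carboxylate acts only as the nucleophile toward the activated primary alcohol, so the crowded carbonyl carbon is never attacked and the acid-sensitive diene is untouched.

Step 15
Reactants: 26 2-(trimethylsilyl)ethyl abietate
Product: 27 13,14-seco keto enal: C14 aldehyde conjugated to C7=C8 with a C9 side chain CH2CH2C(=O)CH(CH3)2
Conditions: O3 (1 equiv), pyridine, CH2Cl2, −78 °C
Reagents that add atoms: ozone, [O-][O+]=O
Why: Ozonolysis stopped after one equivalent, because the C13–C14 bond is the more exposed end of the heteroannular diene and its cleavage leaves C7–C8 as part of an electron-poor enal, while pyridine decomposes the carbonyl oxide so that no peroxide has to be reduced.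

Step 16
Reactants: 27 13,14-seco keto enal
Product: 28 allylic alcohol: 27 with C14H2OH in place of the aldehyde
Conditions: NaBH4, MeOH–CH2Cl2, −78 °C
Reagents that add atoms: none
Why: Chemoselective 1,2-reduction, since at low temperature NaBH4 reduces the aldehyde much faster than the branched isopropyl ketone and leaves the hindered ester alone.

Step 17
Reactants: 28 allylic alcohol
Product: 31 labd-8(17)-ene-type isopropyl ketone with an exocyclic methylene at C8, via sulfonylhydrazine adduct 29 (not isolated), via allylic diazene 30 (not isolated)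
Conditions: 2-O2NC6H4SO2NHNH2, PPh3, DEAD, THF, −30 °C to rt
Reagents that add atoms: none
Why: Reductive 1,3-transposition of an allylic alcohol, in which Mitsunobu displacement by the sulfonyl hydrazide, loss of sulfinic acid on warming and retro-ene loss of N2 deliver hydrogen to C7 and move the double bond to the exocyclic position, so that C14 of abietic acid becomes the labdane C17 methylene.

Step 18
Reactants: 31 labd-8(17)-ene-type isopropyl ketone
Product: 33 C12-hydroxy ketone (both C12 epimers), via potassium enolate 32 (not isolated)
Conditions: KN(SiMe3)2, THF, −78 °C; 2-(phenylsulfonyl)-3-phenyloxaziridine; AcOH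
Reagents that add atoms: 2-(phenylsulfonyl)-3-phenyloxaziridine, O=S(=O)(c1ccccc1)N1OC1c1ccccc1
Why: Kinetic enolisation on the CH2 side of the isopropyl ketone followed by electrophilic hydroxylation with a Davis oxaziridine, a reagent that does not touch the 1,1-disubstituted alkene, and both epimers serve.

Step 19
Reactants: 33 C12-hydroxy ketone
Product: 34 C12 aldehyde (13,14,15,16-tetranorlabd-8(17)-en-12-al 18-ester)
Conditions: NaIO4, THF–H2O, rt
Reagents that add atoms: none
Why: Periodate cleavage of an α-ketol breaks the C12–C13 bond to give the aldehyde and isobutyric acid without affecting the alkene or the ester.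

Step 20
Reactants: 34 C12 aldehyde
Product: 35 C12 acid
Conditions: NaClO2, NaH2PO4, 2-methylbut-2-ene, t-BuOH–H2O, rt
Reagents that add atoms: sodium chlorite, [Na+].[O-]Cl=O
Why: Pinnick oxidation, with 2-methylbut-2-ene in excess to take up hypochlorous acid before it can reach the exocyclic alkene.

Step 21
Reactants: 35 C12 acid
Product: 36 N-acyloxyphthalimide (redox-active ester) of 35
Conditions: N-hydroxyphthalimide, DIC, DMAP (cat.), CH2Cl2, rt
Reagents that add atoms: N-hydroxyphthalimide, O=C1c2ccccc2C(=O)N1O
Why: Carbodiimide (Steglich-type) esterification of the unhindered primary acid gives the redox-active ester.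

Step 22
Reactants: 24 tetraol vinyl iodide; 36 N-acyloxyphthalimide of 35
Product: 37 coupled tetraol with the new C11–C12 bond and an E C12=C13 alkene
Conditions: NiCl2·6H2O (cat.), 2,2'-bipyridine (cat.), AgNO3 (substoichiometric), DMF, Mg anode, carbon cathode, constant current, rt
Reagents that add atoms: none
Why: Nickel-catalysed decarboxylative cross-electrophile alkenylation, in which reduction fragments the N-acyloxyphthalimide to CO2 and the primary C11 radical, this radical is captured by the alkenylnickel species formed from the vinyl iodide, and reductive elimination keeps the E geometry, free hydroxyl groups, silyl enol ether and ester being tolerated.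

Step 23
Reactants: 37 coupled tetraol
Product: 38 protected target: C3-O-TBS ether and 2-(trimethylsilyl)ethyl ester of 39
Conditions: (COCl)2, DMSO, CH2Cl2, −78 °C; Et3N, −78 to 0 °C
Reagents that add atoms: none
Why: Swern oxidation of the primary and the two secondary alcohols in one operation, chosen because activated DMSO does not cleave the tertiary–primary 1,2-diol, cannot oxidise the tertiary alcohol, leaves alkenes, silyl enol ether and ester alone, and erases the two provisional carbinol centres.

Step 24
Reactants: 38 protected target
Product: 39 CNP0124601.1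
Conditions: (Me2N)3S+ Me3SiF2−, DMF, 0 °C; AcOH
Reagents that add atoms: none
Why: Fluoride-induced desilylation, in which attack at silicon frees the enol from its TBS ether and fragments the 2-(trimethylsilyl)ethyl ester to carboxylate, ethene and Me3SiF, so neither the hindered C18 carbonyl nor the base-sensitive β-diketone and α-hydroxy aldehyde meet a hard nucleophile.

Compound list
1 | 1,2,4-trimethoxybenzene | COc1ccc(OC)c(OC)c1 | starting material
2 | 2,3,6-trimethoxyphenyllithium | [Li]c1c(OC)ccc(OC)c1OC | intermediate
3 | 2-(2,3,6-trimethoxyphenyl)propan-2-ol | COc1ccc(OC)c(C(C)(C)O)c1OC | intermediate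
4 | 2-isopropyl-1,3,4-trimethoxybenzene | COc1ccc(OC)c(C(C)C)c1OC | intermediate
5 | (1R,2S,5R)-8-phenylmenthol | O[C@@H]1C[C@H](C)CC[C@H]1C(C)(C)c1ccccc1 | starting material
6 | 8-phenylmenthyl chlorooxoacetate | O=C(Cl)C(=O)O[C@@H]1C[C@H](C)CC[C@H]1C(C)(C)c1ccccc1 | intermediate
7 | 8-phenylmenthyl (3-isopropyl-2,4,5-trimethoxyphenyl)glyoxylate | COc1cc(C(=O)C(=O)O[C@@H]2C[C@H](C)CC[C@H]2C(C)(C)c2ccccc2)c(OC)c(C(C)C)c1OC | intermediate
8 | 6-methylhept-5-en-2-one | CC(C)=CCCC(C)=O | starting material
9 | diethyl 6-methylhepta-1,5-dien-2-yl phosphate | C=C(CCC=C(C)C)OP(=O)(OCC)OCC | intermediate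
10 | 6-methylhept-5-en-1-yne | C#CCCC=C(C)C | intermediate
11 | (E)-(2,6-dimethylhepta-1,5-dienyl)dimethylalane | C[Al](C)/C=C(C)/CCC=C(C)C | intermediate
12 | (E)-1-iodo-2,6-dimethylhepta-1,5-diene | I/C=C(C)/CCC=C(C)C | intermediate
13 | (E)-2,6-dimethylhepta-1,5-dienyllithium | [Li]/C=C(C)/CCC=C(C)C | intermediate
14 | (E)-2,6-dimethylhepta-1,5-dienylmagnesium bromide | Br[Mg]/C=C(C)/CCC=C(C)C | intermediate
15 | 8-phenylmenthyl (2R,3E)-2-hydroxy-2-(3-isopropyl-2,4,5-trimethoxyphenyl)-4,8-dimethylnona-3,7-dienoate | COc1cc([C@@](O)(C(=O)O[C@@H]2C[C@H](C)CC[C@H]2C(C)(C)c2ccccc2)/C=C(C)/CCC=C(C)C)c(OC)c(C(C)C)c1OC | intermediate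
16 | methoxyquinone | COC1=C(C(C)C)C(=O)C([C@@](O)(C(=O)O[C@@H]2C[C@H](C)CC[C@H]2C(C)(C)c2ccccc2)/C=C(C)/CCC=C(C)C)=CC1=O | intermediate
17 | hydroxyquinone | OC1=C(C(C)C)C(=O)C([C@@](O)(C(=O)O[C@@H]2C[C@H](C)CC[C@H]2C(C)(C)c2ccccc2)/C=C(C)/CCC=C(C)C)=CC1=O | intermediate
18 | but-1-en-3-yne | C=CC#C | starting material
19 | (E)-(2-methylbuta-1,3-dienyl)dimethylalane | C[Al](C)/C=C(\C)C=C | intermediate
20 | (E)-1-iodo-2-methylbuta-1,3-diene | I/C=C(\C)C=C | intermediate
21 | bridged diosphenol, key-step precursor | I/C=C(\C)[C@@H]1C[C@@]2([C@@](O)(C(=O)O[C@@H]3C[C@H](C)CC[C@H]3C(C)(C)c3ccccc3)/C=C(C)/CCC=C(C)C)C(=O)[C@]1(C(C)C)C(=O)C(O)=C2 | intermediate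
22 | tetracyclic hydroxy ester vinyl iodide, key-step product | I/C=C(\C)[C@@H]1C[C@@]23C(=O)[C@]1(C(C)C)C(=O)C(O)=C2[C@@]1(C)CCCC(C)(C)[C@@H]1[C@]3(O)C(=O)O[C@@H]1C[C@H](C)CC[C@H]1C(C)(C)c1ccccc1 | intermediate
23 | C3-O-TBS ether of 22 | I/C=C(\C)[C@@H]1C[C@@]23C(=O)[C@]1(C(C)C)C(=O)C(O[Si](C)(C)C(C)(C)C)=C2[C@@]1(C)CCCC(C)(C)[C@@H]1[C@]3(O)C(=O)O[C@@H]1C[C@H](C)CC[C@H]1C(C)(C)c1ccccc1 | intermediate
24 | tetraol vinyl iodide | I/C=C(\C)[C@@H]1C[C@@]23[C@@H](O)[C@]1(C(C)C)[C@@H](O)C(O[Si](C)(C)C(C)(C)C)=C2[C@@]1(C)CCCC(C)(C)[C@@H]1[C@]3(O)CO | intermediate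
25 | abietic acid | CC(C)C1=CC2=CC[C@@H]3[C@@]([C@H]2CC1)(CCC[C@@]3(C)C(=O)O)C | starting material
26 | 2-(trimethylsilyl)ethyl abietate | CC(C)C1=CC2=CC[C@@H]3[C@@]([C@H]2CC1)(CCC[C@@]3(C)C(=O)OCC[Si](C)(C)C)C | intermediate
27 | 13,14-seco keto enal | O=CC1=CC[C@@H]2[C@](C)(CCC[C@@]2(C)C(=O)OCC[Si](C)(C)C)[C@H]1CCC(=O)C(C)C | intermediate
28 | allylic alcohol | OCC1=CC[C@@H]2[C@](C)(CCC[C@@]2(C)C(=O)OCC[Si](C)(C)C)[C@H]1CCC(=O)C(C)C | intermediate
29 | sulfonylhydrazine adduct | NN(CC1=CC[C@@H]2[C@](C)(CCC[C@@]2(C)C(=O)OCC[Si](C)(C)C)[C@H]1CCC(=O)C(C)C)S(=O)(=O)c1ccccc1[N+](=O)[O-] | intermediate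
30 | allylic diazene | N=NCC1=CC[C@@H]2[C@](C)(CCC[C@@]2(C)C(=O)OCC[Si](C)(C)C)[C@H]1CCC(=O)C(C)C | intermediate
31 | labd-8(17)-ene-type isopropyl ketone | C=C1CC[C@@H]2[C@](C)(CCC[C@@]2(C)C(=O)OCC[Si](C)(C)C)[C@H]1CCC(=O)C(C)C | intermediate
32 | potassium enolate | C=C1CC[C@@H]2[C@](C)(CCC[C@@]2(C)C(=O)OCC[Si](C)(C)C)[C@H]1C/C=C(\[O-])C(C)C.[K+] | intermediate
33 | C12-hydroxy ketone (C12 epimers) | C=C1CC[C@@H]2[C@](C)(CCC[C@@]2(C)C(=O)OCC[Si](C)(C)C)[C@H]1CC(O)C(=O)C(C)C | intermediate
34 | C12 aldehyde | C=C1CC[C@@H]2[C@](C)(CCC[C@@]2(C)C(=O)OCC[Si](C)(C)C)[C@H]1CC=O | intermediate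
35 | C12 acid | C=C1CC[C@@H]2[C@](C)(CCC[C@@]2(C)C(=O)OCC[Si](C)(C)C)[C@H]1CC(=O)O | intermediate
36 | N-acyloxyphthalimide of 35 | C=C1CC[C@@H]2[C@](C)(CCC[C@@]2(C)C(=O)OCC[Si](C)(C)C)[C@H]1CC(=O)ON1C(=O)c2ccccc2C1=O | intermediate
37 | coupled tetraol | C=C1CC[C@@H]2[C@](C)(CCC[C@@]2(C)C(=O)OCC[Si](C)(C)C)[C@H]1C/C=C(\C)[C@@H]1C[C@@]23[C@@H](O)[C@]1(C(C)C)[C@@H](O)C(O[Si](C)(C)C(C)(C)C)=C2[C@@]1(C)CCCC(C)(C)[C@@H]1[C@]3(O)CO | intermediate
38 | protected target | C=C1CC[C@@H]2[C@](C)(CCC[C@@]2(C)C(=O)OCC[Si](C)(C)C)[C@H]1C/C=C(\C)[C@@H]1C[C@@]23C(=O)[C@]1(C(C)C)C(=O)C(O[Si](C)(C)C(C)(C)C)=C2[C@@]1(C)CCCC(C)(C)[C@@H]1[C@]3(O)C=O | intermediate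
39 | CNP0124601.1 | C=C1CC[C@@H]2[C@](C)(CCC[C@@]2(C)C(=O)O)[C@H]1C/C=C(\C)[C@@H]1C[C@@]23C(=O)[C@]1(C(C)C)C(=O)C(O)=C2[C@@]1(C)CCCC(C)(C)[C@@H]1[C@]3(O)C=O | target

Total step count: 24.
Longest linear sequence: 13 steps (1, 2, 3, 6, 7, 8, 10, 11, 12, 13, 22, 23, 24) from 1,2,4-trimethoxybenzene. The abietic acid branch runs 11 steps to the target.

Steps most likely to fail

1. **Step 11 (bears the label).**
   - After ring A has closed, the tertiary cation may lose a proton before the weakly nucleophilic, tin-complexed enol carbon reaches it.
   - The second closure may drift to the cis fusion.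
   - The bulky ester, which ends up next to the incoming gem-dimethyl carbon, may slow the fold.
   - The carbinol may ionise after all.

   The fallback replaces the cationic cascade by a radical one, using known metal-hydride hydrogen-atom-transfer chemistry. It sets out from 21 and comes back at 22. Silylation of the diosphenol (TBSOTf, 2,6-lutidine) would give the silyl enol ether of the precursor F1. Fe(acac)3 and PhSiH3 in EtOH would deliver a hydrogen atom to the terminal alkene. The tertiary radical would close ring A 6-endo, and the next tertiary radical would add 5-exo to the β-carbon of the silyloxy enone. Reduction and protonation would then give the saturated α-silyloxy ketone F2. HF·pyridine would free the acyloin F3. Cu(OAc)2 in MeOH would oxidise it to the 1,2-diketone, which enolises to 22.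

2. **Step 10.**
   - Facial selectivity may be poor.
   - The allyl cation may close at its iodine-bearing end in the Diels–Alder sense.
   - The cation may be intercepted by the carbinol oxygen or a quinone oxygen.
   - Bond formation at the hindered quinone carbon may be slow.
   - The side-chain alkene of a second molecule may attack.

3. **Step 22.**
   - Nickel may capture the β-branched primary radical slowly.
   - The radical may rearrange through reversible closure onto the neighbouring exocyclic alkene.
   - The vinyl iodide may undergo protodeiodination.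

   The fallback uses a preformed organozinc and palladium in place of the radical cross-electrophile coupling. It sets out from 35 and 24 and comes back at 37. Decarboxylative iodination of 35 (PhI(OAc)2, I2, light), in which the radical is trapped by iodine far faster than it can rearrange, would give the C11 iodide F4. Zinc insertion (Zn, LiCl, THF) would give the alkylzinc iodide F5. Negishi coupling with 24 (PdCl2(dppf), slow addition of excess F5 to allow for the free hydroxyl groups) would give 37 with retention of the E geometry.

Further compounds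
F1 | step 11 | silyl enol ether of the precursor | I/C=C(\C)[C@@H]1C[C@@]2([C@@](O)(C(=O)O[C@@H]3C[C@H](C)CC[C@H]3C(C)(C)c3ccccc3)/C=C(C)/CCC=C(C)C)C(=O)[C@]1(C(C)C)C(=O)C(O[Si](C)(C)C(C)(C)C)=C2
F2 | step 11 | saturated α-silyloxy ketone | I/C=C(\C)[C@@H]1C[C@@]23C(=O)[C@]1(C(C)C)C(=O)[C@H](O[Si](C)(C)C(C)(C)C)[C@@H]2[C@@]1(C)CCCC(C)(C)[C@@H]1[C@]3(O)C(=O)O[C@@H]1C[C@H](C)CC[C@H]1C(C)(C)c1ccccc1
F3 | step 11 | acyloin | I/C=C(\C)[C@@H]1C[C@@]23C(=O)[C@]1(C(C)C)C(=O)[C@H](O)[C@@H]2[C@@]1(C)CCCC(C)(C)[C@@H]1[C@]3(O)C(=O)O[C@@H]1C[C@H](C)CC[C@H]1C(C)(C)c1ccccc1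
F4 | step 22 | C11 iodide | C=C1CC[C@@H]2[C@](C)(CCC[C@@]2(C)C(=O)OCC[Si](C)(C)C)[C@H]1CI
F5 | step 22 | alkylzinc iodide | C=C1CC[C@@H]2[C@](C)(CCC[C@@]2(C)C(=O)OCC[Si](C)(C)C)[C@H]1C[Zn]I
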